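**Retrosynthetic overview**
1. C3–Br ⇐ C3–CO2H: the last bromine replaces the carboxyl group by ipso-bromodecarboxylation.
2. Carboxylic acid ⇐ methyl ester, and N–CH3 ⇐ N–H + MeI, both in one flask.
3. C5–Br and C6–Br ⇐ double electrophilic bromination of methyl 1H-indole-3-carboxylate; the C3 ester blocks C3 and steers bromine to the benzo ring.
4. No ring is formed: both rings of the indole are bought intact in the starting ester.

Assumption: the target has no stereogenic element, so the "single enantiomer" is simply the achiral compound and no stereocontrol is needed; shelf reagents (Br2, MeI, NBS, bases, acids) are named but not numbered.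

**Route**

Step 1
Reactants: 1 methyl 1H-indole-3-carboxylate
Product: 2 methyl 5,6-dibromo-1H-indole-3-carboxylate
Conditions: Br2 (2.3 equiv), AcOH, rt, 24 h
Reagents that add atoms: bromine, BrBr
Why: Electrophilic aromatic bromination (SEAr), in which the C3 ester blocks C3 and deactivates the pyrrole ring as a vinylogous carbamate, so both bromines enter the benzo ring at C6 and C5, a precedented regioselective dibromination; no stereocentre is formed.

Step 2
Reactants: 2 methyl 5,6-dibromo-1H-indole-3-carboxylate
Product: 4 5,6-dibromo-1-methyl-1H-indole-3-carboxylic acid, via N-methyl ester 3 (not isolated)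
Conditions: NaH, MeI, THF–DMF, 0 °C to rt; then 2 M NaOH, MeOH, 65 °C; then 1 M HCl, 0 °C
Reagents that add atoms: iodomethane, CI; sodium hydroxide, [Na+].[OH-] (its oxygen becomes the carboxyl OH)
Why: N-deprotonation and SN2 N-methylation of the indolide (C3 is blocked, so only N is alkylated) followed by BAc2 ester saponification in the same flask, with cold acidification to release the acid without protodecarboxylation; no stereocentre is formed.

Step 3
Reactants: 4 5,6-dibromo-1-methyl-1H-indole-3-carboxylic acid
Product: 5 3,5,6-tribromo-1-methyl-1H-indole
Conditions: NBS (1.05 equiv), DMF, 0 °C to rt, dark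
Reagents that add atoms: N-bromosuccinimide, O=C1CCC(=O)N1Br
Why: Hunsdiecker-type ipso-bromodecarboxylation, in which electrophilic bromine attacks the most nucleophilic carbon C3 and aromaticity is restored by loss of CO2, so bromine ends up exactly where the carboxyl was while the two aryl bromides are untouched; no stereocentre is formed.

**Compound list**
1 | methyl 1H-indole-3-carboxylate | COC(=O)c1c[nH]c2ccccc12 | starting material
2 | methyl 5,6-dibromo-1H-indole-3-carboxylate | COC(=O)c1c[nH]c2cc(Br)c(Br)cc12 | intermediate
3 | methyl 5,6-dibromo-1-methyl-1H-indole-3-carboxylate (formed in the flask in step 2, not isolated) | COC(=O)c1cn(C)c2cc(Br)c(Br)cc12 | intermediate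
4 | 5,6-dibromo-1-methyl-1H-indole-3-carboxylic acid | OC(=O)c1cn(C)c2cc(Br)c(Br)cc12 | intermediate
5 | 3,5,6-tribromo-1-methyl-1H-indole | Cn1cc(Br)c2cc(Br)c(Br)cc21 | target

**Totals**
Total step count: 3. Longest linear sequence: 3 steps.

**Steps most likely to fail and their fallbacks**
Ranked by risk: step 3, then step 1, then step 2.

Step 1 risks incomplete or excessive bromination, or N-bromination, of the poorly soluble N–H ester, giving mixtures of mono-, di- and tribromides that do not crystallise apart. The fallback reverses the order of N-methylation and ring bromination, so that bromination is run on a different substrate. It sets out from 1, which is N-methylated (NaH, MeI, THF–DMF, 0 °C) to methyl 1-methyl-1H-indole-3-carboxylate F1. F1 has no N–H, is more soluble and can be chromatographed; it is dibrominated (Br2, AcOH, NaOAc buffer, rt) at C5 and C6. This gives 3, now isolated and purified, where the fallback comes back to the route; 3 is saponified to 4 by the NaOH stage of step 2.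

Step 2 risks sluggish saponification of the vinylogous carbamate ester and loss of CO2 from 4 during forcing hydrolysis or acidification, which would destroy the handle that step 3 needs. The fallback gives up the carboxyl group on purpose and installs the C3 bromine by ordinary SEAr. It sets out from 2, which is heated with aqueous NaOH in MeOH in a sealed vessel (about 150 °C), then acidified with HCl and warmed. This saponifies and protodecarboxylates in one pot to give 5,6-dibromo-1H-indole F2. F2 is brominated at its free C3 (NBS, DMF, 0 °C) to 3,5,6-tribromo-1H-indole F3. F3 is N-methylated (NaH, MeI, THF, 0 °C), and the fallback comes back to the route at 5.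

Step 3 risks over-bromination at C2 to the tetrabromide, or a sluggish ipso attack on the electron-poor dibromoindole acid. The fallback separates the loss of CO2 from the C–Br bond formation. It sets out from 4, which is protodecarboxylated by warming in AcOH containing HCl (ipso-protonation at C3, then loss of CO2), or with Ag2CO3 (10 mol %) and AcOH in DMSO at 120 °C. This gives 5,6-dibromo-1-methyl-1H-indole F4. F4 is brominated at C3 with NBS (1.0 equiv) in DMF at 0 °C, and the fallback comes back to the route at 5.

**Further compounds**
F1 | step 1 | methyl 1-methyl-1H-indole-3-carboxylate | COC(=O)c1cn(C)c2ccccc12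
F2 | step 2 | 5,6-dibromo-1H-indole | Brc1cc2cc[nH]c2cc1Br
F3 | step 2 | 3,5,6-tribromo-1H-indole | Brc1c[nH]c2cc(Br)c(Br)cc12
F4 | step 3 | 5,6-dibromo-1-methyl-1H-indole | Cn1ccc2cc(Br)c(Br)cc21
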